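**Plan**

Numbering: C1 benzoyl bridgehead; C2 and C4 ketones on quaternary C3; C5 geranyl bridgehead; C6 (CH2); C7 (CH); C8 (CMe2); C9 bridging ketone; C10 (CH2) and C11 (CH) link C7 to C3; C12 (CMe2), C13, C14 complete the cyclopentane.
Retrosynthesis: cut C5–geranyl, then C1–C8 (tertiary cation onto the enolised acyl dione), then C1–C2 with the C1–benzoyl and C5–C9 acylations, then C5–C6, then C3–C4, and last C3–C11.
Forward: cyclopentane (C3, C11–C14) by contraction of a nine-membered lactone; cycloheptanone (C3, C4, C5, C6, C7, C10, C11) by enolate alkylation; trione ring (C1, C2, C3, C4, C5, C9) by Claisen condensation; ring B (C1, C9, C5, C6, C7, C8) by cation capture; geranyl last.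
Enabling feature: C11, the only stereocentre the cage leaves free, lies on the cyclopentane bond C3–C11, next to C3 (the α-carbon of carbonyl C2) and 1,3 to C7, so this bond can be made by an ester-enolate [3,3] shift of an allylic C7–O ester.
Stereochemistry: C11 from (R)-benzyl glycidyl ether by 1,3-chirality transfer; C3 by acylation anti to the C11 side chain; C7 by an (S)-oxazolidinone alkylation; C1 and C5 are dictated by the cage.

Key step: step 8

Assumption: the di- and triketones 29–31 (and their fallback analogues) are written as keto tautomers although they are largely enolised; carbons that epimerise through the enol are drawn without configuration.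

**Route**

Step 1
Reactants: 1 methyl 3,3-dimethylpent-4-enoate
Product: 2 3,3-dimethylpent-4-en-1-ol
Conditions: LiAlH4, Et2O, 0 °C to rt
Reagents that add atoms: none
Why: Hydride reduction of the ester gives the primary alcohol and leaves the isolated vinyl group untouched.

Step 2
Reactants: 2 3,3-dimethylpent-4-en-1-ol
Product: 3 5-iodo-3,3-dimethylpent-1-ene
Conditions: I2, PPh3, imidazole, CH2Cl2, 0 °C to rt
Reagents that add atoms: iodine, II
Why: Appel-type iodination converts the unhindered primary alcohol into the iodide by SN2 displacement of the oxyphosphonium group.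

Step 3
Reactants: 3 5-iodo-3,3-dimethylpent-1-ene; 4 dimethyl malonate
Product: 5 dimethyl 2-(3,3-dimethylpent-4-en-1-yl)propanedioate
Conditions: NaH, THF–DMF, 0 to 60 °C
Reagents that add atoms: none
Why: Malonic ester alkylation, in which sodium dimethyl malonate displaces the primary iodide by SN2.

Step 4
Reactants: 5 dimethyl 2-(3,3-dimethylpent-4-en-1-yl)propanedioate
Product: 7 5,5-dimethylhept-6-enoic acid, via malonic diacid 6 (not isolated)
Conditions: KOH, MeOH–H2O, reflux; HCl; then 150 °C
Reagents that add atoms: potassium hydroxide, [K+].[OH-]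
Why: Saponification followed by thermal decarboxylation of the malonic acid completes the malonic ester synthesis of the C2–C3–C14–C13–C12–C11 chain.

Step 5
Reactants: 8 (2R)-2-[(benzyloxy)methyl]oxirane
Product: 9 (2R)-1-(benzyloxy)but-3-en-2-ol
Conditions: Me3S+ I−, n-BuLi, THF, −10 °C to rt
Reagents that add atoms: trimethylsulfonium iodide, C[S+](C)C.[I-]
Why: Dimethylsulfonium methylide opens the epoxide at CH2 and the β-sulfonium alkoxide eliminates Me2S (one-carbon homologation of an epoxide to an allylic alcohol); the stereocentre is not touched.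

Step 6
Reactants: 7 5,5-dimethylhept-6-enoic acid; 9 (2R)-1-(benzyloxy)but-3-en-2-ol
Product: 10 (2R)-1-(benzyloxy)but-3-en-2-yl 5,5-dimethylhept-6-enoate
Conditions: EDC·HCl, DMAP, CH2Cl2, 0 °C to rt
Reagents that add atoms: none
Why: Steglich esterification joins the acid and the secondary allylic alcohol without affecting the carbinol stereocentre.

Step 7
Reactants: 10 (2R)-1-(benzyloxy)but-3-en-2-yl 5,5-dimethylhept-6-enoate
Product: 11 (7Z,9R)-9-[(benzyloxy)methyl]-6,6-dimethyloxacyclonon-7-en-2-one
Conditions: second-generation Grubbs catalyst (10 mol %), toluene (2 mM), 80 °C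
Reagents that add atoms: none
Why: Ring-closing olefin metathesis should initiate at the allylic ester vinyl group and close onto the neopentyl-type vinyl group with help from the gem-dimethyl effect, and the nine-membered ring accommodates only the (Z)-alkene.

Step 8
Reactants: 11 (7Z,9R)-9-[(benzyloxy)methyl]-6,6-dimethyloxacyclonon-7-en-2-one
Product: 14 (1S,2S)-2-[(1E)-3-(benzyloxy)prop-1-en-1-yl]-3,3-dimethylcyclopentane-1-carboxylic acid, via silyl ketene acetal 12 (not isolated), via trimethylsilyl ester 13 (not isolated)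
Conditions: LiN(iPr)2, Me3SiCl–Et3N, THF, −78 °C to rt; toluene, 100 °C; then 1 M HCl
Reagents that add atoms: none
Why: Deprotonation at C3 and O-silylation give ketene acetal 12, in which C14 and the ring oxygen are cis on C3=C2 because both lie in the ring; on warming, the array C3=C2–O–C7–C10=C11 undergoes a [3,3]-sigmatropic (Ireland–Claisen) shift that forms C3–C11 and breaks C7–O. The closest known reaction type is the ester-enolate Claisen ring contraction of medium-ring (Z)-alkenyl lactones to cis-2-alkenylcycloalkanecarboxylic acids. The cyclopentane (C3, C14, C13, C12, C11) closes by bonding of the two termini of the sigmatropic array, which the C14–C13–C12 tether holds syn, so the six-centre transition state is a boat and the nine-membered ring contracts by four atoms. C11 is controlled by the (R)-C7–O stereocentre: the shift is suprafacial on the allyl unit, and only the conformer with H7 (not CH2OBn) eclipsing the alkene avoids allylic 1,3-strain against the C12 gem-dimethyl group, so C3 adds to the face from which oxygen leaves and the new alkene is E. C3 is controlled by the ring-enforced ketene acetal geometry and the boat, which place the carboxyl carbon C2 cis to the alkenyl arm. The step needs complete 1,3-transfer in this sense, and the (Z)-alkene, the single lactone stereocentre and in situ silylation of the enolate should secure it.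

Step 9
Reactants: 14 (1S,2S)-2-[(1E)-3-(benzyloxy)prop-1-en-1-yl]-3,3-dimethylcyclopentane-1-carboxylic acid
Product: 15 methyl (1S,2S)-2-[(1E)-3-(benzyloxy)prop-1-en-1-yl]-3,3-dimethylcyclopentane-1-carboxylate
Conditions: MeI, K2CO3, DMF, rt
Reagents that add atoms: iodomethane, CI
Why: O-Methylation of the carboxylate gives the ester needed for enolate chemistry; the C3 configuration is of no consequence because C3 is re-formed in step 18.

Step 10
Reactants: 15 methyl (1S,2S)-2-[(1E)-3-(benzyloxy)prop-1-en-1-yl]-3,3-dimethylcyclopentane-1-carboxylate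
Product: 16 methyl (1S,2S)-2-(3-hydroxypropyl)-3,3-dimethylcyclopentane-1-carboxylate
Conditions: H2 (1 atm), Pd(OH)2/C, EtOAc–EtOH, rt
Reagents that add atoms: none
Why: Catalytic hydrogenation saturates the C10=C7 alkene and then hydrogenolyses the benzyl ether, freeing the primary alcohol on the carbon that becomes C8.

Step 11
Reactants: 16 methyl (1S,2S)-2-(3-hydroxypropyl)-3,3-dimethylcyclopentane-1-carboxylate
Product: 17 3-[(1S,2S)-2-(methoxycarbonyl)-5,5-dimethylcyclopentyl]propanoic acid
Conditions: TEMPO (10 mol %), PhI(OAc)2, MeCN–H2O, rt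
Reagents that add atoms: water, O
Why: Nitroxyl-catalysed oxidation in wet acetonitrile takes the primary alcohol through the aldehyde hydrate to the carboxylic acid (C8) without affecting the ester.

Step 12
Reactants: 17 3-[(1S,2S)-2-(methoxycarbonyl)-5,5-dimethylcyclopentyl]propanoic acid
Product: 19 methyl (1S,2S)-2-{3-[(4S)-4-benzyl-2-oxo-1,3-oxazolidin-3-yl]-3-oxopropyl}-3,3-dimethylcyclopentane-1-carboxylate, via mixed pivalic anhydride 18 (not isolated)
Conditions: t-BuCOCl, Et3N, THF, −20 °C; then (4S)-4-benzyl-1,3-oxazolidin-2-one, LiCl, rt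
Reagents that add atoms: (4S)-4-benzyl-1,3-oxazolidin-2-one, O=C1OC[C@H](Cc2ccccc2)N1
Why: N-Acylation of the oxazolidinone through the mixed anhydride places the Evans auxiliary on the C8 carboxyl, the only activated acyl group.

Step 13
Reactants: 19 methyl (1S,2S)-2-{3-[(4S)-4-benzyl-2-oxo-1,3-oxazolidin-3-yl]-3-oxopropyl}-3,3-dimethylcyclopentane-1-carboxylate
Product: 20 methyl (1S,2S)-2-{(2R)-2-[(benzyloxy)methyl]-3-[(4S)-4-benzyl-2-oxo-1,3-oxazolidin-3-yl]-3-oxopropyl}-3,3-dimethylcyclopentane-1-carboxylate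
Conditions: TiCl4, iPr2NEt, CH2Cl2, 0 °C; BnOCH2Cl, 0 °C
Reagents that add atoms: benzyl chloromethyl ether, ClCOCc1ccccc1
Why: Evans alkylation, in which the chelated (Z)-titanium enolate is attacked on the face opposite the benzyl group of the (S)-auxiliary, introduces C6 and sets C7 as (R).

Step 14
Reactants: 20 methyl (1S,2S)-2-{(2R)-2-[(benzyloxy)methyl]-3-[(4S)-4-benzyl-2-oxo-1,3-oxazolidin-3-yl]-3-oxopropyl}-3,3-dimethylcyclopentane-1-carboxylate
Product: 21 methyl (1S,2S)-2-[(2R)-2-[(benzyloxy)methyl]-3-(ethylsulfanyl)-3-oxopropyl]-3,3-dimethylcyclopentane-1-carboxylate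
Conditions: EtSH, n-BuLi, THF, 0 °C
Reagents that add atoms: ethanethiol, CCS
Why: Lithium ethanethiolate cleaves the imide at the exocyclic carbonyl (transthioesterification), releasing the auxiliary without epimerising C7 and leaving the methyl ester intact.

Step 15
Reactants: 21 methyl (1S,2S)-2-[(2R)-2-[(benzyloxy)methyl]-3-(ethylsulfanyl)-3-oxopropyl]-3,3-dimethylcyclopentane-1-carboxylate
Product: 22 methyl (1S,2S)-2-[(2R)-2-[(benzyloxy)methyl]-3-oxobutyl]-3,3-dimethylcyclopentane-1-carboxylate
Conditions: Me2CuLi (from MeLi and CuI), Et2O, −78 °C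
Reagents that add atoms: lithium dimethylcuprate, [Li+].C[Cu-]C
Why: Thioesters are converted by lithium dialkylcuprates into ketones, while the methyl ester is inert and the weakly basic reagent does not epimerise C7.

Step 16
Reactants: 22 methyl (1S,2S)-2-[(2R)-2-[(benzyloxy)methyl]-3-oxobutyl]-3,3-dimethylcyclopentane-1-carboxylate
Product: 23 methyl (1S,2S)-2-[(2R)-2-[(benzyloxy)methyl]-3-hydroxy-3-methylbutyl]-3,3-dimethylcyclopentane-1-carboxylate
Conditions: MeMgBr, CeCl3, THF, −78 °C
Reagents that add atoms: methylmagnesium bromide, C[Mg]Br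
Why: The organocerium reagent adds to the methyl ketone at −78 °C much faster than to the ester and is too weakly basic to epimerise C7 or eliminate the β-benzyloxy group, completing C8 as a tertiary carbinol.

Step 17
Reactants: 23 methyl (1S,2S)-2-[(2R)-2-[(benzyloxy)methyl]-3-hydroxy-3-methylbutyl]-3,3-dimethylcyclopentane-1-carboxylate
Product: 24 methyl (1S,2S)-2-[(2R)-2-[(benzyloxy)methyl]-3-methyl-3-[(triethylsilyl)oxy]butyl]-3,3-dimethylcyclopentane-1-carboxylate
Conditions: Et3SiOTf, 2,6-lutidine, CH2Cl2, 0 °C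
Reagents that add atoms: triethylsilyl trifluoromethanesulfonate, CC[Si](CC)(CC)OS(=O)(=O)C(F)(F)F
Why: Silylation with the silyl triflate protects the tertiary alcohol against the strong bases that follow and keeps it as a latent C8 cation.

Step 18
Reactants: 24 methyl (1S,2S)-2-[(2R)-2-[(benzyloxy)methyl]-3-methyl-3-[(triethylsilyl)oxy]butyl]-3,3-dimethylcyclopentane-1-carboxylate
Product: 25 methyl (1S,2R)-1-acetyl-2-[(2R)-2-[(benzyloxy)methyl]-3-methyl-3-[(triethylsilyl)oxy]butyl]-3,3-dimethylcyclopentane-1-carboxylate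
Conditions: LiN(iPr)2, THF, −78 °C; enolate added to AcCl, −78 °C
Reagents that add atoms: acetyl chloride, CC(Cl)=O
Why: C-Acylation of the lithium ester enolate by the acid chloride (Claisen-type acylation) creates quaternary C3, and the electrophile enters anti to the C11 side chain so that acetyl carbon C4 is trans and ester carbon C2 cis to C10.

Step 19
Reactants: 25 methyl (1S,2R)-1-acetyl-2-[(2R)-2-[(benzyloxy)methyl]-3-methyl-3-[(triethylsilyl)oxy]butyl]-3,3-dimethylcyclopentane-1-carboxylate
Product: 26 methyl (1S,2R)-1-acetyl-2-[(2R)-2-(hydroxymethyl)-3-methyl-3-[(triethylsilyl)oxy]butyl]-3,3-dimethylcyclopentane-1-carboxylate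
Conditions: H2 (1 atm), Pd/C, EtOAc, rt
Reagents that add atoms: none
Why: Hydrogenolysis removes the benzyl ether on C6 and leaves the ketone, ester and silyl ether untouched.

Step 20
Reactants: 26 methyl (1S,2R)-1-acetyl-2-[(2R)-2-(hydroxymethyl)-3-methyl-3-[(triethylsilyl)oxy]butyl]-3,3-dimethylcyclopentane-1-carboxylate
Product: 27 methyl (1S,2R)-1-acetyl-2-[(2S)-2-(iodomethyl)-3-methyl-3-[(triethylsilyl)oxy]butyl]-3,3-dimethylcyclopentane-1-carboxylate
Conditions: I2, PPh3, imidazole, toluene, 0 to 40 °C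
Reagents that add atoms: iodine, II
Why: Appel-type iodination turns the primary alcohol on C6 into the leaving group for ring closure (the descriptor at C7 changes only because iodine raises the priority of C6).

Step 21
Reactants: 27 methyl (1S,2R)-1-acetyl-2-[(2S)-2-(iodomethyl)-3-methyl-3-[(triethylsilyl)oxy]butyl]-3,3-dimethylcyclopentane-1-carboxylate
Product: 28 methyl (3aS,7S,8aR)-1,1-dimethyl-4-oxo-7-{2-[(triethylsilyl)oxy]propan-2-yl}octahydroazulene-3a(1H)-carboxylate
Conditions: LiN(iPr)2, THF–DMPU, −78 °C to rt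
Reagents that add atoms: none
Why: The kinetic enolate of the methyl ketone, the only enolisable position, displaces the iodide in a 7-exo-tet alkylation that forms C5–C6 and the trans-fused cycloheptanone, helped by the quaternary C3.

Step 22
Reactants: 28 methyl (3aS,7S,8aR)-1,1-dimethyl-4-oxo-7-{2-[(triethylsilyl)oxy]propan-2-yl}octahydroazulene-3a(1H)-carboxylate
Product: 29 5-acetyl derivative of 28 (C5–C9 bond; C5 epimers and enol)
Conditions: LiN(iPr)2 (2.2 equiv), THF, −78 °C; 1-acetyl-1H-benzotriazole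
Reagents that add atoms: 1-acetyl-1H-benzotriazole, CC(=O)n1nnc2ccccc12
Why: The ketone enolate is C-acylated by the N-acylbenzotriazole at C5, its only α-CH2, to give the 1,3-diketone (crossed Claisen acylation).

Step 23
Reactants: 29 5-acetyl derivative of 28
Product: 30 5-(3-oxo-3-phenylpropanoyl) derivative of 28 (chain C5–C9(=O)–C1H2–C(=O)Ph)
Conditions: LiN(iPr)2 (3.3 equiv), THF, −78 to 0 °C; PhCO2Me
Reagents that add atoms: methyl benzoate, COC(=O)c1ccccc1
Why: The 1,3-diketone dianion reacts at its terminal carbanion C1 with the ester (acylation of a β-diketone dianion) to give the 1,3,5-triketone that already carries the benzoyl group.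

Step 24
Reactants: 30 5-(3-oxo-3-phenylpropanoyl) derivative of 28
Product: 31 tricyclic benzoyl trione (trione ring C1–C2–C3–C4–C5–C9 bridged from C3 to C5 by C11–C10–C7–C6; C1 carries H and benzoyl, C7 carries CMe2OSiEt3)
Conditions: KOtBu (1.1 equiv), THF, 0 to 50 °C; then 1 M HCl
Reagents that add atoms: none
Why: The benzoyl-stabilised enolate at C1 attacks the C2 ester in a 6-exo-trig Claisen (Dieckmann-type) condensation, which is driven by formation of the acidic 2-acyl-1,3-dione, while the epimerisable C5 adopts the configuration that lets C9 bridge to C2.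

Step 25
Reactants: 31 tricyclic benzoyl trione
Product: 32 cage tetraketone with hydrogen at C5 (5-desgeranyl target)
Conditions: MeSO3H, CH2Cl2, 0 °C to rt
Reagents that add atoms: none
Why: Acid ionises the tertiary silyl ether to the C8 cation, which the enol carbon C1 of the acyl dione captures in a six-membered closure (cationic C-alkylation as used for adamantane-type acylphloroglucinols); O-alkylation should be reversible under these conditions and the configuration at C1 is dictated by the cage.

Step 26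
Reactants: 32 cage tetraketone with hydrogen at C5
Product: 33 target CNP0168637.1
Conditions: lithium 2,2,6,6-tetramethylpiperidide, THF, −78 °C; geranyl bromide, −78 to −20 °C
Reagents that add atoms: geranyl bromide, CC(C)=CCC/C(C)=C/CBr
Why: The bridgehead C5–H between two ketones is removed by the hindered, non-reducing amide and the bridgehead carbanion is alkylated at the primary carbon of the allylic bromide (bridgehead lithiation–alkylation of bicyclic polyketones), with retention enforced by the cage and the (E)-alkene preserved.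

**Compound list**

1 | methyl 3,3-dimethylpent-4-enoate | COC(=O)CC(C)(C)C=C | starting material
2 | 3,3-dimethylpent-4-en-1-ol | OCCC(C)(C)C=C | intermediate
3 | 5-iodo-3,3-dimethylpent-1-ene | ICCC(C)(C)C=C | intermediate
4 | dimethyl malonate | COC(=O)CC(=O)OC | starting material
5 | dimethyl 2-(3,3-dimethylpent-4-en-1-yl)propanedioate | COC(=O)C(CCC(C)(C)C=C)C(=O)OC | intermediate
6 | 2-(3,3-dimethylpent-4-en-1-yl)propanedioic acid | OC(=O)C(CCC(C)(C)C=C)C(O)=O | intermediate (not isolated)
7 | 5,5-dimethylhept-6-enoic acid | OC(=O)CCCC(C)(C)C=C | intermediate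
8 | (2R)-2-[(benzyloxy)methyl]oxirane, (R)-benzyl glycidyl ether | C1[C@@H](O1)COCc1ccccc1 | starting material
9 | (2R)-1-(benzyloxy)but-3-en-2-ol | C=C[C@@H](O)COCc1ccccc1 | intermediate
10 | (2R)-1-(benzyloxy)but-3-en-2-yl 5,5-dimethylhept-6-enoate | C=CC(C)(C)CCCC(=O)O[C@@H](COCc1ccccc1)C=C | intermediate
11 | (7Z,9R)-9-[(benzyloxy)methyl]-6,6-dimethyloxacyclonon-7-en-2-one | O=C1CCCC(C)(C)/C=C\[C@H](COCc2ccccc2)O1 | intermediate
12 | (9R)-9-[(benzyloxy)methyl]-6,6-dimethyl-2-[(trimethylsilyl)oxy]oxacyclonona-2,7-diene (ring silyl ketene acetal) | C[Si](C)(C)O/C1=C/CCC(C)(C)/C=C\[C@H](COCc2ccccc2)O1 | intermediate (not isolated)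
13 | trimethylsilyl (1S,2S)-2-[(1E)-3-(benzyloxy)prop-1-en-1-yl]-3,3-dimethylcyclopentane-1-carboxylate | C[Si](C)(C)OC(=O)[C@H]1CCC(C)(C)[C@H]1/C=C/COCc1ccccc1 | intermediate (not isolated)
14 | (1S,2S)-2-[(1E)-3-(benzyloxy)prop-1-en-1-yl]-3,3-dimethylcyclopentane-1-carboxylic acid (carboxyl cis to the alkenyl arm) | OC(=O)[C@H]1CCC(C)(C)[C@H]1/C=C/COCc1ccccc1 | intermediate
15 | methyl (1S,2S)-2-[(1E)-3-(benzyloxy)prop-1-en-1-yl]-3,3-dimethylcyclopentane-1-carboxylate | COC(=O)[C@H]1CCC(C)(C)[C@H]1/C=C/COCc1ccccc1 | intermediate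
16 | methyl (1S,2S)-2-(3-hydroxypropyl)-3,3-dimethylcyclopentane-1-carboxylate | COC(=O)[C@H]1CCC(C)(C)[C@H]1CCCO | intermediate
17 | 3-[(1S,2S)-2-(methoxycarbonyl)-5,5-dimethylcyclopentyl]propanoic acid | COC(=O)[C@H]1CCC(C)(C)[C@H]1CCC(O)=O | intermediate
18 | mixed anhydride of 17 with pivalic acid | COC(=O)[C@H]1CCC(C)(C)[C@H]1CCC(=O)OC(=O)C(C)(C)C | intermediate (not isolated)
19 | methyl (1S,2S)-2-{3-[(4S)-4-benzyl-2-oxo-1,3-oxazolidin-3-yl]-3-oxopropyl}-3,3-dimethylcyclopentane-1-carboxylate | COC(=O)[C@H]1CCC(C)(C)[C@H]1CCC(=O)N1C(=O)OC[C@@H]1Cc1ccccc1 | intermediate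
20 | methyl (1S,2S)-2-{(2R)-2-[(benzyloxy)methyl]-3-[(4S)-4-benzyl-2-oxo-1,3-oxazolidin-3-yl]-3-oxopropyl}-3,3-dimethylcyclopentane-1-carboxylate | COC(=O)[C@H]1CCC(C)(C)[C@H]1C[C@H](COCc1ccccc1)C(=O)N1C(=O)OC[C@@H]1Cc1ccccc1 | intermediate
21 | methyl (1S,2S)-2-[(2R)-2-[(benzyloxy)methyl]-3-(ethylsulfanyl)-3-oxopropyl]-3,3-dimethylcyclopentane-1-carboxylate | COC(=O)[C@H]1CCC(C)(C)[C@H]1C[C@H](COCc1ccccc1)C(=O)SCC | intermediate
22 | methyl (1S,2S)-2-[(2R)-2-[(benzyloxy)methyl]-3-oxobutyl]-3,3-dimethylcyclopentane-1-carboxylate | COC(=O)[C@H]1CCC(C)(C)[C@H]1C[C@H](COCc1ccccc1)C(C)=O | intermediate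
23 | methyl (1S,2S)-2-[(2R)-2-[(benzyloxy)methyl]-3-hydroxy-3-methylbutyl]-3,3-dimethylcyclopentane-1-carboxylate | COC(=O)[C@H]1CCC(C)(C)[C@H]1C[C@H](COCc1ccccc1)C(C)(C)O | intermediate
24 | methyl (1S,2S)-2-[(2R)-2-[(benzyloxy)methyl]-3-methyl-3-[(triethylsilyl)oxy]butyl]-3,3-dimethylcyclopentane-1-carboxylate | COC(=O)[C@H]1CCC(C)(C)[C@H]1C[C@H](COCc1ccccc1)C(C)(C)O[Si](CC)(CC)CC | intermediate
25 | methyl (1S,2R)-1-acetyl-2-[(2R)-2-[(benzyloxy)methyl]-3-methyl-3-[(triethylsilyl)oxy]butyl]-3,3-dimethylcyclopentane-1-carboxylate (acetyl trans, ester cis to the side chain) | COC(=O)[C@@]1(C(C)=O)CCC(C)(C)[C@H]1C[C@H](COCc1ccccc1)C(C)(C)O[Si](CC)(CC)CC | intermediate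
26 | methyl (1S,2R)-1-acetyl-2-[(2R)-2-(hydroxymethyl)-3-methyl-3-[(triethylsilyl)oxy]butyl]-3,3-dimethylcyclopentane-1-carboxylate | COC(=O)[C@@]1(C(C)=O)CCC(C)(C)[C@H]1C[C@H](CO)C(C)(C)O[Si](CC)(CC)CC | intermediate
27 | methyl (1S,2R)-1-acetyl-2-[(2S)-2-(iodomethyl)-3-methyl-3-[(triethylsilyl)oxy]butyl]-3,3-dimethylcyclopentane-1-carboxylate | COC(=O)[C@@]1(C(C)=O)CCC(C)(C)[C@H]1C[C@H](CI)C(C)(C)O[Si](CC)(CC)CC | intermediate
28 | methyl (3aS,7S,8aR)-1,1-dimethyl-4-oxo-7-{2-[(triethylsilyl)oxy]propan-2-yl}octahydroazulene-3a(1H)-carboxylate (trans-fused) | COC(=O)[C@@]12CCC(C)(C)[C@H]1C[C@@H](C(C)(C)O[Si](CC)(CC)CC)CCC2=O | intermediate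
29 | 5-acetyl derivative of 28 (1,3-diketone C4/C9) | COC(=O)[C@@]12CCC(C)(C)[C@H]1C[C@@H](C(C)(C)O[Si](CC)(CC)CC)CC(C(C)=O)C2=O | intermediate
30 | 5-(3-oxo-3-phenylpropanoyl) derivative of 28 (1,3,5-triketone) | COC(=O)[C@@]12CCC(C)(C)[C@H]1C[C@@H](C(C)(C)O[Si](CC)(CC)CC)CC(C(=O)CC(=O)c1ccccc1)C2=O | intermediate
31 | tricyclic benzoyl trione (trione ring bridged C3 to C5 by C11–C10–C7–C6, cyclopentane fused at C3–C11, CMe2OSiEt3 on C7) | O=C(c1ccccc1)C1C(=O)[C@@]23CCC(C)(C)[C@H]2C[C@@H](C(C)(C)O[Si](CC)(CC)CC)C[C@@H](C1=O)C3=O | intermediate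
32 | cage tetraketone with hydrogen at C5 (5-desgeranyl target) | [C@@H]12C[C@H]3C[C@@H]4C(C)(C)CC[C@]4(C1=O)C(=O)[C@@](C(=O)c1ccccc1)(C2=O)C3(C)C | intermediate
33 | CNP0168637.1 | CC(C)=CCC/C(C)=C/C[C@@]12C[C@H]3C[C@@H]4C(C)(C)CC[C@]4(C1=O)C(=O)[C@@](C(=O)c1ccccc1)(C2=O)C3(C)C | target

**Step count and risks**

Total steps: 26. Longest linear sequence: 25 steps (steps 1–4 and 6–26; step 5 is a one-step side branch).

Steps most likely to fail:

1. Step 25. The tertiary cation may be trapped by an enol oxygen to give a cyclic enol ether, or may undergo a 1,2-hydride shift from C7 and elimination, faster than C1 attacks it. The fallback avoids a free cation. From 31, Bu4NF in THF removes the silyl group to give the tertiary alcohol, 7-(2-hydroxypropan-2-yl) trione F1. The Burgess reagent dehydrates it to the 7-isopropenyl trione F2. A cationic monovalent gold catalyst, (Ph3P)AuCl/AgOTf in toluene, then adds the C1–H of the acyl dione across the 1,1-disubstituted alkene in the Markovnikov, 6-exo sense (metal-catalysed hydroalkylation of an unactivated alkene by a 1,3-dicarbonyl compound), and the route is rejoined at 32.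

2. Step 26. Bridgehead deprotonation may lose out to attack of the base or of the carbanion on the aryl ketone, or the cage may open by retro-Claisen cleavage. The fallback puts the geranyl group on C5 while C5 is still an ordinary 1,3-diketone carbon. From 29, K2CO3 and geranyl bromide in acetone give the C-alkylated diketone, C5-geranyl diketone F3 (the isomer with acetyl cis to the ester is needed). LiN(iPr)2 and PhCO2Me acylate the acetyl methyl group to the geranylated triketone F4. KOtBu closes the trione ring between two quaternary centres to the geranylated tricyclic trione F5. Bu4NF gives the tertiary alcohol F6, and the Burgess reagent the isopropenyl compound F7. The gold-catalysed hydroalkylation described under step 25 should engage the 1,1-disubstituted alkene in preference to the trisubstituted ones, form C1–C8 and give 33 directly.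

3. Step 7. Intermolecular metathesis at the unhindered allylic vinyl group (oligomer formation) may outrun closure of the strained nine-membered ring onto the neopentyl-type vinyl group. The fallback makes the (Z)-alkene from an alkyne and closes the ring at the ester bond. From 7, Br2 in CH2Cl2 gives 6,7-dibromo-5,5-dimethylheptanoic acid F8, and KOtBu in DMSO gives 5,5-dimethylhept-6-ynoic acid F9. Its dilithio salt (n-BuLi, 2 equiv) is acylated by 2-(benzyloxy)-N-methoxy-N-methylacetamide to the ynone acid F10. Transfer hydrogenation with RuCl(p-cymene)[(S,S)-TsDPEN] and HCO2H–Et3N should give the (R)-propargylic alcohol F11 on the usual facial model. Semihydrogenation over Pd/CaCO3 poisoned with Pb(OAc)2 and quinoline gives the (Z)-hydroxy acid F12. Yamaguchi lactonisation (2,4,6-trichlorobenzoyl chloride, Et3N; then DMAP, toluene, high dilution) returns to 11.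

**Further compounds**

F1 | step 25 | 7-(2-hydroxypropan-2-yl) tricyclic benzoyl trione (desilylated 31) | O=C(c1ccccc1)C1C(=O)[C@@]23CCC(C)(C)[C@H]2C[C@@H](C(C)(C)O)C[C@@H](C1=O)C3=O
F2 | step 25 | 7-isopropenyl tricyclic benzoyl trione | O=C(c1ccccc1)C1C(=O)[C@@]23CCC(C)(C)[C@H]2C[C@@H](C(C)=C)C[C@@H](C1=O)C3=O
F3 | step 26 | C5-geranyl diketone (5-acetyl-5-geranyl derivative of 28, acetyl cis to the ester) | COC(=O)[C@@]12CCC(C)(C)[C@H]1C[C@@H](C(C)(C)O[Si](CC)(CC)CC)C[C@@](C/C=C(\C)CCC=C(C)C)(C(C)=O)C2=O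
F4 | step 26 | geranylated triketone (5-geranyl-5-(3-oxo-3-phenylpropanoyl) derivative of 28) | COC(=O)[C@@]12CCC(C)(C)[C@H]1C[C@@H](C(C)(C)O[Si](CC)(CC)CC)C[C@@](C/C=C(\C)CCC=C(C)C)(C(=O)CC(=O)c1ccccc1)C2=O
F5 | step 26 | geranylated tricyclic trione (5-geranyl analogue of 31) | O=C(c1ccccc1)C1C(=O)[C@@]23CCC(C)(C)[C@H]2C[C@@H](C(C)(C)O[Si](CC)(CC)CC)C[C@@](C/C=C(\C)CCC=C(C)C)(C1=O)C3=O
F6 | step 26 | tertiary alcohol (desilylated F5) | O=C(c1ccccc1)C1C(=O)[C@@]23CCC(C)(C)[C@H]2C[C@@H](C(C)(C)O)C[C@@](C/C=C(\C)CCC=C(C)C)(C1=O)C3=O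
F7 | step 26 | isopropenyl compound (5-geranyl analogue of F2) | O=C(c1ccccc1)C1C(=O)[C@@]23CCC(C)(C)[C@H]2C[C@@H](C(C)=C)C[C@@](C/C=C(\C)CCC=C(C)C)(C1=O)C3=O
F8 | step 7 | 6,7-dibromo-5,5-dimethylheptanoic acid | OC(=O)CCCC(C)(C)C(Br)CBr
F9 | step 7 | 5,5-dimethylhept-6-ynoic acid | OC(=O)CCCC(C)(C)C#C
F10 | step 7 | 9-(benzyloxy)-5,5-dimethyl-8-oxonon-6-ynoic acid | OC(=O)CCCC(C)(C)C#CC(=O)COCc1ccccc1
F11 | step 7 | (8R)-9-(benzyloxy)-8-hydroxy-5,5-dimethylnon-6-ynoic acid | OC(=O)CCCC(C)(C)C#C[C@@H](O)COCc1ccccc1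
F12 | step 7 | (6Z,8R)-9-(benzyloxy)-8-hydroxy-5,5-dimethylnon-6-enoic acid | OC(=O)CCCC(C)(C)/C=C\[C@@H](O)COCc1ccccc1
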